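## Analysis of the target

Eremophilane numbering is used. Ring A is C1, C2, C3, C4, C5, C10. Ring B is C5, C6, C7, C8, C9, C10. C14 is the methyl on C5, C15 the methyl on C4, and the side chain is C11(C13)–C12.

- The target is a cis-fused decalin with five stereocentres (3S,4R,5R,10S,11R). It carries a (Z)-2-methylbut-2-enoate (angelate) on O3, a tertiary alcohol at C10, the enone C6=C7–C8=O and the free acid C12.
- **First feature.** On ring A the groups O3, C15, C14 and O10 sit on the four neighbouring carbons C3, C4, C5 and C10. All four lie on one face, in the O/Me/Me/O order of 2,3-dimethylhydroquinone (1). With H in place of C6 and C9 this ring would be a meso compound.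
- **Second feature.** The chain C9–C8(=O)–C7–C11(C13)–C12O2H is an unbroken 2-methyl-4-oxopentanoic acid (18). It is tied to ring A through both α-carbons of its ketone: C9 to C10 at the aldol level, and C7 to C6 at the aldol-condensation level. Ring B is therefore the C5–C10 edge of ring A, plus the single carbon C6, plus this three-carbon segment.
- C11 is cut off from the ring stereocentres by the sp2 carbon C7, so it cannot be relayed and must be set on its own.
- **Sensitive groups.**
  - The β-hydroxy ketone can undergo retro-aldol cleavage or dehydrate to the cross-conjugated dienone.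
  - C11–H is allylic and α to the acid, so it can epimerise, and C6=C7 can slip to C7=C11.
  - The angelate loses its Z geometry with acid, nucleophiles or heat.
- **What makes it hard.** The quaternary C5 lies between the stereocentre C4 and the fully substituted C10. Four substituents crowd one face. Ring B also has an oxidation pattern (enone plus retained ketol) that a normal annulation destroys.

## Retrosynthetic reasoning

**22 to 11 and 19 (C6=C7 and C9–C10).** Ring B is cut at the two bonds that join the keto acid segment to ring A.
- This frees the whole C7–C9/C11–C13 unit as the bis-silylated keto acid 19. It leaves ring A as the keto acetal 11, a 1,3-dielectrophile with C6 at the aldehyde level and C10 as a ketone.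
- The cut is made here and not at C5–C6 for three reasons. No oxidation state has to be changed afterwards. The two halves each carry their own stereocentres. The acid needs no protecting group.
- The forward reaction must join C7 to C6 first and C9 to C10 second. It must keep the C10 hydroxyl and form the double bond only inside the ring, where its geometry is fixed.

**19 to 18, 16, 14, then 12 and 13 (C7–C11).** C11 is made where it is easiest, in a five-carbon acid, by auxiliary-controlled alkylation of 12 with 13. The methallyl group is a masked acetonyl group: ozonolysis of 16 gives the ketone C8 with its methyl C9 in 18. Silylation to 19 fixes which α-carbon of the ketone reacts first.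

**11 to 9 and 10 (C5–C6).** The quaternary centre is formed with the smallest possible carbon electrophile, the cation derived from 10, on the tetrasubstituted enol silane 9. Only one stereochemical question remains, the face of C5, and the neighbouring C15 methyl answers it. The acetal keeps C6 silent until the last step.

**9 to 8, 7, 6, then 3 and 4 (O3–acyl bond and C10 oxidation level).** The angelate is put on early. At that stage the alcohol sits on a simple monocyclic ring and no ketol, enone or acid is present. Every later step is run cold under Lewis acid catalysis or with brief mild base. The acetate of 6 only marks the carbinol that becomes the C10 ketone of 8.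

**3 to 2 to 1 (no C–C bond; stereocentres as a group).**
- The all-cis O/Me/Me/O array is the result of adding six hydrogens to one face of 1. The product 2 is meso, so one enzymatic acylation to 3 fixes the absolute configuration of C3 and C4.
- C5 and C10 are later planarised and rebuilt under the control of these two centres.
- All eight carbons and both oxygens of ring A are bought in one compound.

## Alternatives that were turned down

**Alternative 1:** the textbook cut at C5–C6 and C9–C10, in which ring B comes from a four-carbon enone by Robinson annulation on a ketone of the type of 8. The forward key step is a Michael addition at C5 followed by aldol condensation, giving the octalone A1. It was turned down for the following reasons.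
- The condensation removes exactly the oxygen that the target keeps at C10. That oxygen would have to be returned by nucleophilic epoxidation of C9=C10 and reductive opening.
- C6=C7 would then need a regioselective dehydrogenation of a ketone that enolises to both sides.
- The side chain would have to be attached at C7 by an alkylation that has no control over C11.
- Each of these is a separate operation on a base-sensitive ketol. The annulation that looks short therefore costs at least seven further steps.

**Alternative 2:** a cut at C4–C5 with ring B bought as a phenol. The forward key step is a carbenoid or acid-induced para-alkylative dearomatisation of the diazo ketone A2, giving the cross-conjugated dienone A3. It was turned down on two selectivity grounds that lie in the structure.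
- The tether on C10 reaches C9 (unsubstituted, ortho to the phenol oxygen) as easily as C5 (methyl-bearing). Attack at C9 is made irreversible by rearomatisation.
- In A3 the formal hydration must pick the β,β-disubstituted C10 over the β-monosubstituted C6, against the normal order of conjugate addition.
- In addition, C5 would have to be set by a catalyst in the presence of the remote C11 centre.

**Alternative 3:** a cut at C4–C5 through the Claisen retron O=C3–C4–C5–C6=C7. The forward key step is the [3,3] rearrangement of the propenyl ether A4 to the aldehyde A5. It carries the configuration of the C7 carbinol to the quaternary C5 and leaves C6=C7 in place. The step itself is attractive, but it was turned down for what remains after it.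
- A5 still lacks C1 and C2.
- The C10 carbinol would have to be made by an intermolecular addition to the ketone on the face of the bulky C4 branch.
- C8 needs an allylic oxidation.
- The whole side chain, with C11, is missing.
- The way from A5 to the target is therefore longer than the complete route chosen here.

Key step: step 12

Assumption: the target is treated as the open γ-keto acid that is drawn; a ring–chain equilibrium with the lactol at C8 does not change the route.

## Steps

Step 1
Reactants: 1 2,3-dimethylbenzene-1,4-diol
Product: 2 (1R,2S,3R,4S)-2,3-dimethylcyclohexane-1,4-diol (all-cis, meso)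
Conditions: H2 (50 bar), Rh/Al2O3 (5 wt%), i-PrOH, 50 °C; recrystallisation
Reagents that add atoms: none
Why: Heterogeneous arene hydrogenation; the ring stays bound to rhodium by one face and all six hydrogens arrive from that face, so both OH and both CH3 groups end up on the other face. The all-cis diol is achiral and already shows the relative configuration of C3, C4, C5 and C10.

Step 2
Reactants: 2 (1R,2S,3R,4S)-2,3-dimethylcyclohexane-1,4-diol
Product: 3 (1R,2S,3R,4S)-4-hydroxy-2,3-dimethylcyclohexyl acetate
Conditions: immobilised Candida antarctica lipase B, vinyl acetate, t-BuOMe, 30 °C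
Reagents that add atoms: vinyl acetate, C=COC(C)=O
Why: Lipase-catalysed desymmetrisation of a meso diol by irreversible transesterification; lipases acylate the carbinol whose large flank (CHCH3) and small flank (CH2) are placed as in an (R)-alcohol, here the future C10, so the absolute configuration of C3 and C4 is fixed in one event. The minor enantiomer of 3 is acylated a second time faster, which should raise the enantiomeric purity.

Step 3
Reactants: 3 (1R,2S,3R,4S)-4-hydroxy-2,3-dimethylcyclohexyl acetate; 4 angelic acid, (Z)-2-methylbut-2-enoic acid
Product: 6 (1S,2R,3S,4R)-4-acetoxy-2,3-dimethylcyclohexyl (Z)-2-methylbut-2-enoate, via mixed anhydride 5 (not isolated)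
Conditions: 4, 2,4,6-Cl3C6H2COCl, Et3N, toluene, 23 °C; then 3, 80 °C
Reagents that add atoms: none
Why: Yamaguchi esterification; in 5 the aroyl carbonyl is shielded by two ortho chlorines, so the alcohol attacks the angeloyl carbonyl. No nucleophilic catalyst is present that could add to the enoate, so the Z geometry should be kept; no stereocentre is touched.

Step 4
Reactants: 6 (1S,2R,3S,4R)-4-acetoxy-2,3-dimethylcyclohexyl (Z)-2-methylbut-2-enoate
Product: 7 (1S,2R,3S,4R)-4-hydroxy-2,3-dimethylcyclohexyl (Z)-2-methylbut-2-enoate
Conditions: K2CO3 (0.2 equiv), MeOH, 0 °C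
Reagents that add atoms: none
Why: Chemoselective transesterification; an acetate is methanolysed much faster than the α-branched, conjugated angelate, and the 1,4-relation of the two oxygens rules out acyl migration.

Step 5
Reactants: 7 (1S,2R,3S,4R)-4-hydroxy-2,3-dimethylcyclohexyl (Z)-2-methylbut-2-enoate
Product: 8 (1S,2R,3S)-2,3-dimethyl-4-oxocyclohexyl (Z)-2-methylbut-2-enoate
Conditions: (n-Pr4N)RuO4 (5 mol%), N-methylmorpholine N-oxide, 4 Å sieves, CH2Cl2, 23 °C
Reagents that add atoms: none
Why: Ley–Griffith oxidation under neutral conditions that leave the enoate alone; the angelate is γ to the new ketone on both paths, so it cannot be eliminated. C5 becomes epimerisable, which does not matter because it is planarised in step 6.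

Step 6
Reactants: 8 (1S,2R,3S)-2,3-dimethyl-4-oxocyclohexyl (Z)-2-methylbut-2-enoate
Product: 9 (1S,2R)-2,3-dimethyl-4-(trimethylsilyloxy)cyclohex-3-en-1-yl (Z)-2-methylbut-2-enoate
Conditions: Me3SiOTf, Et3N, CH2Cl2, 0 to 23 °C
Reagents that add atoms: trimethylsilyl trifluoromethanesulfonate, C[Si](C)(C)OS(=O)(=O)C(F)(F)F
Why: Soft enolisation under equilibrating conditions (the ammonium triflate shuttles protons) favours the more substituted enol silane C5=C10; C3 and C4 are not acidic and keep their configuration.

Step 7
Reactants: 9 (1S,2R)-2,3-dimethyl-4-(trimethylsilyloxy)cyclohex-3-en-1-yl (Z)-2-methylbut-2-enoate; 10 trimethyl orthoformate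
Product: 11 (1S,2R,3S)-3-(dimethoxymethyl)-2,3-dimethyl-4-oxocyclohexyl (Z)-2-methylbut-2-enoate
Conditions: 10, Me3SiOTf (10 mol%), CH2Cl2, −78 to −40 °C
Reagents that add atoms: none
Why: Mukaiyama-type reaction of an enol silane with an orthoester; the small dimethoxycarbenium ion can build the quaternary C5. To avoid allylic 1,2-strain with C14 the C15 methyl stands pseudoaxial, and the cation enters anti to it along the axial, chair-forming path, so C6 becomes trans to C15 and C14 stays cis to C15.

Step 8
Reactants: 12 (S)-4-benzyl-3-propionyloxazolidin-2-one; 13 3-bromo-2-methylprop-1-ene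
Product: 14 (S)-4-benzyl-3-[(R)-2,4-dimethylpent-4-enoyl]oxazolidin-2-one
Conditions: NaN(SiMe3)2, THF, −78 °C; 13, −78 to −30 °C
Reagents that add atoms: none
Why: Evans alkylation; the chelated Z-enolate is shielded on one face by the benzyl group, so the allylic bromide enters from the other face and sets C11 as (R) while forming the C7–C11 bond.

Step 9
Reactants: 14 (S)-4-benzyl-3-[(R)-2,4-dimethylpent-4-enoyl]oxazolidin-2-one
Product: 16 (R)-2,4-dimethylpent-4-enoic acid, via peroxy acid 15 (not isolated)
Conditions: LiOH, H2O2, THF–H2O, 0 °C; Na2SO3; HCl
Reagents that add atoms: hydrogen peroxide, OO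
Why: Hydroperoxide cleavage of an N-acyloxazolidinone; the small, weakly basic hydroperoxide anion attacks the exocyclic carbonyl without enolisation at C11, and sulfite reduces 15 to the acid.

Step 10
Reactants: 16 (R)-2,4-dimethylpent-4-enoic acid
Product: 18 (R)-2-methyl-4-oxopentanoic acid, via ozonide 17 (not isolated)
Conditions: O3, CH2Cl2, −78 °C; Me2S, −78 to 23 °C
Reagents that add atoms: ozone, [O-][O+]=O
Why: Ozonolysis of the 1,1-disubstituted alkene gives the methyl ketone C8 with C9 under neutral conditions that cannot touch C11.

Step 11
Reactants: 18 (R)-2-methyl-4-oxopentanoic acid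
Product: 19 trimethylsilyl (R,Z)-2-methyl-4-(trimethylsilyloxy)pent-3-enoate
Conditions: Me3SiOTf (2.1 equiv), Et3N, Et2O, 0 to 23 °C; distillation
Reagents that add atoms: trimethylsilyl trifluoromethanesulfonate, C[Si](C)(C)OS(=O)(=O)C(F)(F)F
Why: Silylation of the acid and soft enolisation of the ketone under equilibrating conditions, which favour the internal (Z)-enol silane C7=C8. A ketone is enolised far faster than a silyl ester, so with the reagent limited to two equivalents C11 should stay untouched.

Step 12
Reactants: 11 (1S,2R,3S)-3-(dimethoxymethyl)-2,3-dimethyl-4-oxocyclohexyl (Z)-2-methylbut-2-enoate; 19 trimethylsilyl (R,Z)-2-methyl-4-(trimethylsilyloxy)pent-3-enoate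
Product: 22 (3S,4R,5R,10S,11R)-3-angeloyloxy-10-hydroxy-8-oxoeremophil-6-en-12-oic acid (CNP0307859.1), via methoxy ketone silyl ester 20 (not isolated), via bicyclic methoxy ketol 21 (not isolated)
Conditions: Me3SiOTf (0.1 equiv), CH2Cl2, −78 °C; then NaOMe (3 equiv), MeOH, −20 to 0 °C; 1 M HCl to pH 4, 0 °C
Reagents that add atoms: none
Why: Me3SiOTf ionises the acetal of 11 to the C6 oxocarbenium ion, C7 of the enol silane 19 adds to it (Mukaiyama aldol reaction of an acetal) and the silyl group leaves with a methoxide, giving 20 as a mixture at the transient centres C6 and C7. Methanolic NaOMe then frees the carboxylate, the C9 enolate of the methyl ketone adds to the C10 ketone to give 21 (the ketol stage of a Robinson annulation is the closest known reaction type), and the C7 enolate of 21 expels the C6 methoxide (E1cB) to give the enone of 22. Ring B closes in the 6-(enolendo)-exo-trig mode; the C7 enolate could reach C10 only through a four-membered ring. C10 is the only lasting new stereocentre: the tether starts at C6 on the face of ring A opposite to C14 and delivers C9 to the same face of the carbonyl through a chair-like transition state, so O10 becomes cis to C14 as in the cis-fused ketols of Robinson annulations, and because the aldol is reversible the less strained cis-fused ketol should also be collected by equilibration. C6 and C7 become sp2, so their mixture has no consequence, and because the double bond is formed inside the ring its geometry cannot be wrong. Three selectivities are needed: the acetal must react before the ketone (under catalytic Me3SiOTf acetals react, hindered ketones and enoates do not), C7 must be the first nucleophile and not C9 (fixed by the position of the enol silane in 19), and the ring must close before methanol is lost (the C9 methyl protons are removed faster than the hindered tertiary C7–H, and methoxide can add back to any open-chain enone). During the basic stage C11 is protected as the α-carbon of a carboxylate, and the low temperature should spare the angelate and the C10 hydroxyl.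

## Compound list

1 | 2,3-dimethylbenzene-1,4-diol (2,3-dimethylhydroquinone) | Cc1c(O)ccc(O)c1C | starting material
2 | (1R,2S,3R,4S)-2,3-dimethylcyclohexane-1,4-diol (all-cis, meso) | O[C@H]1CC[C@@H](O)[C@@H](C)[C@H]1C | intermediate
3 | (1R,2S,3R,4S)-4-hydroxy-2,3-dimethylcyclohexyl acetate | O[C@H]1CC[C@@H](OC(C)=O)[C@@H](C)[C@H]1C | intermediate
4 | angelic acid, (Z)-2-methylbut-2-enoic acid | C/C=C(/C)C(=O)O | starting material
5 | (Z)-2-methylbut-2-enoic 2,4,6-trichlorobenzoic anhydride | C/C=C(/C)C(=O)OC(=O)c1c(Cl)cc(Cl)cc1Cl | intermediate
6 | (1S,2R,3S,4R)-4-acetoxy-2,3-dimethylcyclohexyl (Z)-2-methylbut-2-enoate | C/C=C(/C)C(=O)O[C@H]1CC[C@@H](OC(C)=O)[C@@H](C)[C@H]1C | intermediate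
7 | (1S,2R,3S,4R)-4-hydroxy-2,3-dimethylcyclohexyl (Z)-2-methylbut-2-enoate | C/C=C(/C)C(=O)O[C@H]1CC[C@@H](O)[C@@H](C)[C@H]1C | intermediate
8 | (1S,2R,3S)-2,3-dimethyl-4-oxocyclohexyl (Z)-2-methylbut-2-enoate | C/C=C(/C)C(=O)O[C@H]1CCC(=O)[C@@H](C)[C@H]1C | intermediate
9 | (1S,2R)-2,3-dimethyl-4-(trimethylsilyloxy)cyclohex-3-en-1-yl (Z)-2-methylbut-2-enoate | C/C=C(/C)C(=O)O[C@H]1CCC(O[Si](C)(C)C)=C(C)[C@H]1C | intermediate
10 | trimethyl orthoformate | COC(OC)OC | starting material
11 | (1S,2R,3S)-3-(dimethoxymethyl)-2,3-dimethyl-4-oxocyclohexyl (Z)-2-methylbut-2-enoate | C/C=C(/C)C(=O)O[C@H]1CCC(=O)[C@](C)(C(OC)OC)[C@H]1C | intermediate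
12 | (S)-4-benzyl-3-propionyloxazolidin-2-one | CCC(=O)N1[C@@H](Cc2ccccc2)COC1=O | starting material
13 | 3-bromo-2-methylprop-1-ene | C=C(C)CBr | starting material
14 | (S)-4-benzyl-3-[(R)-2,4-dimethylpent-4-enoyl]oxazolidin-2-one | C=C(C)C[C@@H](C)C(=O)N1[C@@H](Cc2ccccc2)COC1=O | intermediate
15 | (R)-2,4-dimethylpent-4-eneperoxoic acid | C=C(C)C[C@@H](C)C(=O)OO | intermediate
16 | (R)-2,4-dimethylpent-4-enoic acid | C=C(C)C[C@@H](C)C(=O)O | intermediate
17 | (2R)-2-methyl-3-(3-methyl-1,2,4-trioxolan-3-yl)propanoic acid (ozonide, ring carbon undefined) | CC1(C[C@@H](C)C(=O)O)OCOO1 | intermediate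
18 | (R)-2-methyl-4-oxopentanoic acid | CC(=O)C[C@@H](C)C(=O)O | intermediate
19 | trimethylsilyl (R,Z)-2-methyl-4-(trimethylsilyloxy)pent-3-enoate | C/C(O[Si](C)(C)C)=C/[C@@H](C)C(=O)O[Si](C)(C)C | intermediate
20 | trimethylsilyl (2R)-3-acetyl-4-[(1S,2R,3S)-3-angeloyloxy-1,2-dimethyl-6-oxocyclohexyl]-4-methoxy-2-methylbutanoate (mixture at C6 and C7) | C/C=C(/C)C(=O)O[C@H]1CCC(=O)[C@](C)(C(OC)C(C(C)=O)[C@@H](C)C(=O)O[Si](C)(C)C)[C@H]1C | intermediate
21 | (3S,4R,5S,10S,11R)-3-angeloyloxy-10-hydroxy-6-methoxy-8-oxoeremophilan-12-oic acid (mixture at C6 and C7; sodium salt in the flask) | C/C=C(/C)C(=O)O[C@H]1CC[C@]2(O)CC(=O)C([C@@H](C)C(=O)O)C(OC)[C@]2(C)[C@H]1C | intermediate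
22 | (3S,4R,5R,10S,11R)-3-angeloyloxy-10-hydroxy-8-oxoeremophil-6-en-12-oic acid (CNP0307859.1) | C/C=C(/C)C(=O)O[C@H]1CC[C@]2(O)CC(=O)C([C@@H](C)C(=O)O)=C[C@]2(C)[C@H]1C | target

## Step count and least certain steps

Total step count: 12. Longest linear sequence: 8 (steps 1 to 7 and step 12). The second branch has 5 steps (steps 8 to 12).

**Step 12 (key step).**
- *What may go wrong.*
  - The C6–C7 bond has to form at a neopentyl oxocarbenium ion with a branched enol silane and may be slow.
  - In the basic stage, methanol may be lost from the open-chain stage before the ring closes. That gives an enone whose geometry holds C9 away from C10.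
  - Dehydration at C10, or methanolysis and Z-to-E isomerisation of the angelate, may set in if the basic stage has to be prolonged.
- *Fallback.* Ring B is closed at C6=C7 instead of at C9–C10, so that alkene geometry cannot matter. The fallback sets out from 18 and 11 and returns to the route at 22.
  - Acid 18 is converted with allyl bromide and K2CO3 into allyl (R)-2-methyl-4-oxopentanoate F1.
  - The kinetic C9 enolate of F1 (LiN(i-Pr)2, then CeCl3, THF, −78 °C) is added to the C10 ketone of 11. Addition should take place by axial attack on the conformer with axial C14, giving the tertiary aldol F2.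
  - Mild hydrolysis of the acetal (pyridinium tosylate, wet acetone) gives the keto aldehyde F3.
  - Dibenzylammonium trifluoroacetate in toluene brings about the intramolecular aldol condensation of C7 with C6 to the allyl ester of the target F4.
  - Pd(PPh3)4 and morpholine in THF remove the allyl group and return to 22.

**Step 6.**
- *What may go wrong.* Enolisation toward C1 competes, because the tetrasubstituted enol silane suffers allylic strain between C14 and C15. The resulting mixture of regioisomers would carry the one-carbon unit to C1 in step 7.
- *Fallback.* The enol silane is made regiospecifically by conjugate reduction. The fallback sets out from 8 and returns to the route at 11.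
  - Ketone 8 is brominated at the more substituted α-carbon (PhNMe3Br3, THF) to the bromo ketone F5.
  - Dehydrobromination (Li2CO3, LiBr, DMF) gives the tetrasubstituted enone F6.
  - 1,4-Hydrosilylation (Et3SiH, RhCl(PPh3)3, toluene) delivers hydrogen to C4 anti to the angelate. This restores C15 cis to O3 and gives the triethylsilyl enol ether F7.
  - F7 reacts with 10 under the conditions of step 7 and returns to the route at 11.

**Step 2.**
- *What may go wrong.* The lipase may discriminate poorly between the two enantiotopic carbinols. Each is flanked by a cis methyl group and is axial in one chair, which slows the acylation and lowers the enantiomeric purity.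
- *Fallback.* A redox desymmetrisation replaces the acyl transfer. The fallback sets out from 2 and returns to the route at 8.
  - An (R)-selective alcohol dehydrogenase, with acetone as hydrogen acceptor, oxidises only the future C10 carbinol of 2. The product is (2S,3R,4S)-4-hydroxy-2,3-dimethylcyclohexanone F8.
  - F8 is esterified with the mixed anhydride 5 as in step 3 and returns to the route at 8.

**Step 1.**
- *What may go wrong.* Partly hydrogenated keto tautomers may leave the catalyst surface and bind again by the other face. This erodes the all-cis selectivity at the carbinol carbons. Some C–O hydrogenolysis is also possible.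
- *Fallback.* The phenols are masked so that no keto tautomer can form. The fallback sets out from 1 and returns to the route at 2.
  - Hydroquinone 1 is silylated (t-BuMe2SiCl, imidazole) to the bis(silyl ether) F9.
  - F9 is hydrogenated over Rh/C in hexane to the all-cis bis(silyl ether) F10.
  - Bu4NF in THF returns to the route at 2.

## Further compounds

F1 | step 12 | allyl (R)-2-methyl-4-oxopentanoate | CC(=O)C[C@@H](C)C(=O)OCC=C
F2 | step 12 | allyl (2R)-5-[4-angeloyloxy-2-(dimethoxymethyl)-1-hydroxy-2,3-dimethylcyclohexyl]-2-methyl-4-oxopentanoate (O10 cis to C14) | C/C=C(/C)C(=O)O[C@H]1CC[C@](O)(CC(=O)C[C@@H](C)C(=O)OCC=C)[C@](C)(C(OC)OC)[C@H]1C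
F3 | step 12 | allyl (2R)-5-[4-angeloyloxy-2-formyl-1-hydroxy-2,3-dimethylcyclohexyl]-2-methyl-4-oxopentanoate | C/C=C(/C)C(=O)O[C@H]1CC[C@](O)(CC(=O)C[C@@H](C)C(=O)OCC=C)[C@](C)(C=O)[C@H]1C
F4 | step 12 | allyl ester of 22 | C/C=C(/C)C(=O)O[C@H]1CC[C@]2(O)CC(=O)C([C@@H](C)C(=O)OCC=C)=C[C@]2(C)[C@H]1C
F5 | step 6 | (1S,2S)-3-bromo-2,3-dimethyl-4-oxocyclohexyl (Z)-2-methylbut-2-enoate | C/C=C(/C)C(=O)O[C@H]1CCC(=O)C(C)(Br)[C@H]1C
F6 | step 6 | (S)-2,3-dimethyl-4-oxocyclohex-2-en-1-yl (Z)-2-methylbut-2-enoate | C/C=C(/C)C(=O)O[C@H]1CCC(=O)C(C)=C1C
F7 | step 6 | (1S,2R)-2,3-dimethyl-4-(triethylsilyloxy)cyclohex-3-en-1-yl (Z)-2-methylbut-2-enoate | C/C=C(/C)C(=O)O[C@H]1CCC(O[Si](CC)(CC)CC)=C(C)[C@H]1C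
F8 | step 2 | (2S,3R,4S)-4-hydroxy-2,3-dimethylcyclohexan-1-one | O[C@H]1CCC(=O)[C@@H](C)[C@H]1C
F9 | step 1 | 1,4-bis(tert-butyldimethylsilyloxy)-2,3-dimethylbenzene | Cc1c(O[Si](C)(C)C(C)(C)C)ccc(O[Si](C)(C)C(C)(C)C)c1C
F10 | step 1 | all-cis-1,4-bis(tert-butyldimethylsilyloxy)-2,3-dimethylcyclohexane (meso) | CC(C)(C)[Si](C)(C)O[C@H]1CC[C@@H](O[Si](C)(C)C(C)(C)C)[C@@H](C)[C@H]1C
A1 | alternative 1 | 3-(tert-butyldimethylsilyloxy)-4,5-dimethyl octal-9-en-8-one (eremophilane numbering, no side chain) | CC(C)(C)[Si](C)(C)O[C@H]1CCC2=CC(=O)CC[C@]2(C)[C@H]1C
A2 | alternative 2 | methyl (R)-2-[4-(4-diazo-3-oxopentyl)-2-hydroxy-5-methylphenyl]propanoate | COC(=O)[C@H](C)c1cc(C)c(CCC(=O)C(C)=[N+]=[N-])cc1O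
A3 | alternative 2 | methyl 3,8-dioxoeremophila-6,9-dien-12-oate | O=C1CCC2=CC(=O)C([C@@H](C)C(=O)OC)=C[C@]2(C)[C@H]1C
A4 | alternative 3 | (S)-2-methyl-4-[(E)-prop-1-enyloxy]cyclohex-2-en-1-one | C/C=C/O[C@H]1CCC(=O)C(C)=C1
A5 | alternative 3 | 2-(1-methyl-2-oxocyclohex-3-en-1-yl)propanal with the C4 and C5 configuration of the target | O=C[C@H](C)[C@@]1(C)C=CCCC1=O
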